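Product counted in mM is what this row asks for, and the percentages of the earlier runs hide it.

| flask | substrate | gas phase | catalyst | remark | time |
|---|---|---|---|---|---|
| Sunday's | 30 mM | 3.6 mM (held) | 64 µM | run made earlier |  |
| Tuesday's | 380 mM | 3.6 mM (held) | 64 µM | run made earlier |  |
| teal | 20 mM | 3.6 mM (held) | 64 µM |  | 3.0 h |
| green | 40 mM | 3.6 mM (held) | 64 µM |  | 3.0 h |
| ochre | 80 mM | 3.6 mM (held) | 64 µM |  | 3.0 h |
| amber | 150 mM | 3.6 mM (held) | 64 µM |  | 3.0 h |
| blue | 300 mM | 3.6 mM (held) | 64 µM |  | 3.0 h |

- Sunday's (time / min: product / %, substrate / %): 20.0: 0.7, 98.9; 40.0: 1.4, 98.5; 50.0: 1.5, 97.8; 80.0: 3.5, 94.8; 90.0: 6.6, 93.1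
- Tuesday's (time / min: product / %, substrate / %): 8.00: 0.1, 100.8; 25.0: 0, 99.6; 40.0: 0.8, 99.5; 60.0: 0.3, 100.0; 90.0: 1.8, 98.1

(readings scatter by 0.5 percentage points)

- at the start none of the gas is dissolved
- steps thought possible: substrate + dissolved gas + catalyst -> catalyst + product; gas phase <-> dissolved gas
- "hardly changes" means that all values lie within two and a half points (for a concentration: within two and a half percent of the largest)

* [product] at the end for teal, green, ochre, amber, blue, in this order
* how the row runs (rises all the way / falls, then rises / hardly changes / rises, then falls / falls all the way)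

Turn the question round. With gas phase and catalyst held as here, a falling row needs more substrate to give less [product] at equal time. The test is whether Tuesday's [product] stands below Sunday's. The last readings of both runs, at 90.0 min, show the opposite:

[product], Sunday = 6.6% × 30 mM = 1.98 mM

[product], Tuesday = 1.8% × 380 mM = 6.84 mM

Tuesday's [product] is higher than Sunday's by 4.86 mM. The scatter of Tuesday's reading is 1.90 mM, so the gap spans 2.56 scatters. But the charge rose 12.7-fold and the [product] read 3.45-fold:

n = ln(6.84 mM / 1.98 mM) / ln(380 mM / 30 mM) = 0.488

This n is the return on substrate, the apparent order in substrate: the logarithm of the product ratio over the logarithm of the charge ratio, at equal time. Along a row at one time, with gas phase and catalyst held, a positive n means a rise and a negative n a fall. As a reading, n carries the scatter: with Tuesday's [product] one scatter lower, it is 0.360, still positive.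

The reckoning made here carries n over to 3.0 h. By this reckoning the row rises, and blue over teal, a charge ratio of 15.0, comes to 3.75.

The forecast gives 3.8 mM, 6.5 mM, 9.3 mM, 11 mM and 12.5 mM, rises all the way, a blue over teal of 3.29, lower than the 3.75 reckoned here, on the ground that “No inhibition step is listed, so I expect no fall.”

The flask gives 3.24 mM, 4.88 mM, 6.45 mM, 7.51 mM and 8.26 mM: rises all the way.

    substrate + dissolved gas + catalyst → catalyst + product (k = 5.98 × 10⁵ M⁻² h⁻¹)
    gas phase ⇌ dissolved gas, rate k2*(csat - [dissolved gas]) (kL = 0.845 h⁻¹)

At the end, dissolved gas stands at 1.99 mM in teal and 0.253 mM in blue. Blue over teal in [product] is 2.55, lower than the reckoned 3.75. Taken from teal to blue, n is 0.346. From teal to green it is 0.591, and from amber to blue it is 0.137.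

All runs are simulated on assumed constants.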